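**Plan**
- Target and retrosynthesis: the upper unit has 2-aryl and 3-OH cis and the C4 aryl trans to the 3-OH, so the target is epigallocatechin-(4β→6)-epigallocatechin 3-O-gallate, both units 2R,3R. The cuts, in order: the thirteen benzyl ethers and a C8–Br blocking group; the interflavan C4–C6′ bond (upper C4 cation + lower C6); the upper C3–O and C4–O bonds (back to a flav-3-ene); the O1–C2 bond of the upper pyran ring; the chalcone C=C bond. The lower unit is cut at its gallate ester into natural (−)-epigallocatechin and tri-O-benzylgallic acid.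
- Forward: an A-ring ketone and a B-ring aldehyde are joined to a 2′-hydroxychalcone and reduced; the upper pyran ring is closed by O1–C2 bond formation; C3 and C4 are oxygenated. In parallel, (−)-epigallocatechin is benzylated, galloylated and brominated at C8. The lower unit is attached through its C6 to the upper C4, and one hydrogenolysis unmasks everything.
- Feature used: upper C2 is benzylic to the pyrogallol B-ring and, through C3=C4, conjugated with the phloroglucinol A-ring whose ortho oxygen is O1. The reduced chalcone therefore ionises to a planar 1,3-diarylallyl cation (an O-protonated vinyl ortho-quinone methide) that closes 6-endo at C2 inside a chiral ion pair, whatever the configuration of the precursor.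
- Stereochemistry: upper C2 from the chiral counter-anion (step 3); upper C3 relayed from C2 (bromine anti to the aryl group, then epoxide closure puts oxygen cis to it); upper C4 from attack trans to the C3–OH on the C4 cation (step 9); lower C2 and C3 from (−)-epigallocatechin.

Key step: step 3

Remark: 1, 2, 9 and 11 are taken as purchased; ion pairs and benzylic cations are treated as transient species inside the Why lines, and only the neutral in-flask epoxide of step 5 carries a number of its own.

Step 1
Reactants: 1 1-[2,4-bis(benzyloxy)-6-hydroxyphenyl]ethan-1-one; 2 3,4,5-tris(benzyloxy)benzaldehyde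
Product: 3 (E)-1-[2,4-bis(benzyloxy)-6-hydroxyphenyl]-3-[3,4,5-tris(benzyloxy)phenyl]prop-2-en-1-one
Conditions: KOH (50% aq), EtOH/THF, rt
Reagents that add atoms: none
Why: Claisen–Schmidt condensation of an aryl methyl ketone with a non-enolisable aldehyde, in which E1cB dehydration gives the E-alkene and the phenoxide form of the 2′-hydroxychalcone resists closure to the flavanone under these basic conditions.

Step 2
Reactants: 3 (E)-2′-hydroxychalcone
Product: 4 rac-3,5-bis(benzyloxy)-2-{(E)-1-hydroxy-3-[3,4,5-tris(benzyloxy)phenyl]prop-2-en-1-yl}phenol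
Conditions: NaBH4, THF/EtOH, 0 °C → rt; NaHCO3 work-up without acid, used crude
Reagents that add atoms: none
Why: 1,2-hydride reduction of the chalcone carbonyl (the first half of the classical flav-3-ene synthesis from 2′-hydroxychalcones), the new carbinol centre being left racemic on purpose because it is erased in step 3.

Step 3
Reactants: 4 racemic allylic alcohol
Product: 5 (2S)-5,7-bis(benzyloxy)-2-[3,4,5-tris(benzyloxy)phenyl]-2H-chromene
Conditions: BINOL-derived chiral N-triflylphosphoramide (5 mol %), toluene (high dilution), 4 Å MS, −78 °C; Et3N quench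
Reagents that add atoms: none
Why: The chiral strong Brønsted acid protonates the C4 hydroxyl of 4, which is benzylic to the 2,4,6-trioxygenated A-ring, and loss of water gives the planar 1,3-diarylallyl cation (an O-protonated vinylogous ortho-quinone methide) held as a contact ion pair whose phosphoramide anion is hydrogen-bonded to the one free phenolic OH; after rotation about the C3–C4 bond the phenol oxygen closes onto C2, the allyl terminus benzylic to the B-ring, and the catalyst is released. The closest known reaction type is the chiral N-triflylphosphoramide-catalysed intramolecular allylic substitution of o-hydroxyaryl allylic alcohols to 2H-chromenes through chiral contact ion pairs, with the palladium-catalysed 6-endo allylic etherification to 2-aryl-2H-chromenes as its metal counterpart. The pyran ring closes in the 6-endo-trig mode, formally an oxa-6π electrocyclisation of the acid-bound Z-quinone methide. The new stereocentre C2 is set by the chiral counter-anion alone, so both enantiomers of 4 and any E/Z isomers converge on (2S)-5 through the same achiral cation (2S here is the same spatial arrangement as 2R in the target, the descriptor changing because C3 is sp2); the catalyst antipode that gives this series would be fixed in a preliminary screen. The step needs O- over C-alkylation and intra- over intermolecular capture, which should be secured by the hydrogen-bonded ortho OH (the two other A-ring oxygens are benzyl ethers and closure at C4 would give a four-membered ring), by high dilution and by −78 °C, which should also keep the product C2–O bond from re-ionising before the quench.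

Step 4
Reactants: 5 (2S)-flav-3-ene
Product: 6 (2R,3S,4R)-5,7-bis(benzyloxy)-3-bromo-2-[3,4,5-tris(benzyloxy)phenyl]chroman-4-ol
Conditions: NBS (1.05 equiv), THF/H2O, 0 °C, dark
Reagents that add atoms: N-bromosuccinimide O=C1CCC(=O)N1Br; water O
Why: Bromohydrin formation of a 2H-chromene, in which Br+ adds to C3 from the face anti to the 2-aryl group because only this regiochemistry gives the C4 cation stabilised by the 5,7-dioxygenated A-ring, and water then adds to C4 trans to bromine (3β-Br, 4α-OH).

Step 5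
Reactants: 6 trans-bromohydrin
Product: 8 (2R,3R,4S)-5,7-bis(benzyloxy)-4-(2-ethoxyethoxy)-2-[3,4,5-tris(benzyloxy)phenyl]chroman-3-ol, via epoxide 7 (not isolated)
Conditions: K2CO3, 2-ethoxyethanol/THF, rt → 40 °C
Reagents that add atoms: 2-ethoxyethanol CCOCCO
Why: Intramolecular Williamson closure (C4–O− anti-periplanar to C3–Br, anti-E2 being impossible because H2 and H4 are both syn to bromine) gives the epoxide with oxygen cis to the 2-aryl group, and solvolytic opening at the doubly oxygen-stabilised benzylic C4 by the alcohol leaves the 3-OH cis to the aryl group (2R,3R), the C4 configuration being of no consequence because C4 is ionised again in step 9.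

Step 6
Reactants: 9 (−)-epigallocatechin
Product: 10 (2R,3R)-5,7-bis(benzyloxy)-2-[3,4,5-tris(benzyloxy)phenyl]chroman-3-ol (5,7,3′,4′,5′-penta-O-benzyl-epigallocatechin)
Conditions: BnBr (5.5 equiv), K2CO3, degassed DMF, 0 °C → rt, Ar
Reagents that add atoms: benzyl bromide BrCc1ccccc1
Why: Williamson etherification of the five phenolic hydroxyls, the carbonate base being strong enough for the phenols but not for the secondary C3 alcohol, which stays free, and the mild, oxygen-free conditions being chosen so that C2 is not epimerised through a B-ring quinone methide and the pyrogallol ring is not oxidised.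

Step 7
Reactants: 10 penta-O-benzyl-epigallocatechin; 11 3,4,5-tris(benzyloxy)benzoic acid
Product: 12 5,7,3′,4′,5′,3″,4″,5″-octa-O-benzyl-epigallocatechin 3-O-gallate (octa-O-benzyl-EGCG)
Conditions: DCC (1.5 equiv), DMAP (cat.), CH2Cl2, 0 °C → rt
Reagents that add atoms: none
Why: Steglich esterification of the single free (axial, secondary) hydroxyl through the DMAP-acylpyridinium of the O-acylisourea, which acylates oxygen without touching the C3–O bond, so that both stereocentres of the chiral-pool unit are retained.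

Step 8
Reactants: 12 octa-O-benzyl-EGCG
Product: 13 8-bromo-octa-O-benzyl-EGCG
Conditions: NBS (1.0 equiv), CH2Cl2, −78 °C → rt
Reagents that add atoms: N-bromosuccinimide O=C1CCC(=O)N1Br
Why: Electrophilic aromatic bromination, which on 5,7-di-O-benzylflavans goes to C8 of the A-ring, so that C6 remains as the only nucleophilic carbon for step 9 and the bromine is removed again in step 10.

Step 9
Reactants: 8 4β-(2-ethoxyethoxy)-penta-O-benzyl-epigallocatechin; 13 8-bromo-octa-O-benzyl-EGCG
Product: 14 penta-O-benzyl-epigallocatechin-(4β→6)-8-bromo-octa-O-benzyl-EGCG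
Conditions: 13 (3 equiv), TMSOTf (0.2 equiv), CH2Cl2, −78 → −40 °C; Et3N quench
Reagents that add atoms: none
Why: Lewis acid-promoted Friedel–Crafts interflavan coupling, in which ionisation of the 4-alkoxy group gives the A-ring-stabilised C4 cation that is attacked by C6 of 13 from the face trans to the pseudo-axial C3–OH (3,4-trans, 4β, the selectivity known for 2,3-cis electrophiles), while the C8 bromine of 13 enforces the 4→6 link and the excess of 13 suppresses self-condensation.

Step 10
Reactants: 14 protected dimer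
Product: 15 epigallocatechin-(4β→6)-epigallocatechin 3-O-gallate (CNP0204196.2)
Conditions: H2 (1 atm), Pd(OH)2/C, Et3N, THF/MeOH/H2O, rt
Reagents that add atoms: none
Why: Catalytic hydrogenolysis should cleave the thirteen benzyl ethers and the aryl C–Br bond in one operation, the amine buffering the HBr so that the acid-labile interflavan bond and the gallate ester survive and no stereocentre is touched.

**Compound list**
1 | 1-[2,4-bis(benzyloxy)-6-hydroxyphenyl]ethan-1-one | CC(=O)c1c(O)cc(OCc2ccccc2)cc1OCc1ccccc1 | starting material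
2 | 3,4,5-tris(benzyloxy)benzaldehyde | O=Cc1cc(OCc2ccccc2)c(OCc2ccccc2)c(OCc2ccccc2)c1 | starting material
3 | (E)-1-[2,4-bis(benzyloxy)-6-hydroxyphenyl]-3-[3,4,5-tris(benzyloxy)phenyl]prop-2-en-1-one (2′-hydroxychalcone) | O=C(/C=C/c1cc(OCc2ccccc2)c(OCc2ccccc2)c(OCc2ccccc2)c1)c1c(O)cc(OCc2ccccc2)cc1OCc1ccccc1 | intermediate
4 | rac-3,5-bis(benzyloxy)-2-{(E)-1-hydroxy-3-[3,4,5-tris(benzyloxy)phenyl]prop-2-en-1-yl}phenol (racemic at the carbinol carbon) | OC(/C=C/c1cc(OCc2ccccc2)c(OCc2ccccc2)c(OCc2ccccc2)c1)c1c(O)cc(OCc2ccccc2)cc1OCc1ccccc1 | intermediate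
5 | (2S)-5,7-bis(benzyloxy)-2-[3,4,5-tris(benzyloxy)phenyl]-2H-chromene (penta-O-benzyl flav-3-ene, 2-aryl α) | c1ccccc1COc1cc(OCc2ccccc2)c2C=C[C@@H](c3cc(OCc4ccccc4)c(OCc4ccccc4)c(OCc4ccccc4)c3)Oc2c1 | intermediate
6 | (2R,3S,4R)-5,7-bis(benzyloxy)-3-bromo-2-[3,4,5-tris(benzyloxy)phenyl]chroman-4-ol (2α-aryl, 3β-Br, 4α-OH) | c1ccccc1COc1cc(OCc2ccccc2)c2[C@@H](O)[C@H](Br)[C@@H](c3cc(OCc4ccccc4)c(OCc4ccccc4)c(OCc4ccccc4)c3)Oc2c1 | intermediate
7 | (2R,3R,4R)-5,7-bis(benzyloxy)-3,4-epoxy-2-[3,4,5-tris(benzyloxy)phenyl]chroman (3α,4α-epoxide, cis to the aryl group; not isolated) | c1ccccc1COc1cc(OCc2ccccc2)c2[C@H]3O[C@H]3[C@@H](c3cc(OCc4ccccc4)c(OCc4ccccc4)c(OCc4ccccc4)c3)Oc2c1 | intermediate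
8 | (2R,3R,4S)-5,7-bis(benzyloxy)-4-(2-ethoxyethoxy)-2-[3,4,5-tris(benzyloxy)phenyl]chroman-3-ol (4β-(2-ethoxyethoxy)-penta-O-benzyl-epigallocatechin) | c1ccccc1COc1cc(OCc2ccccc2)c2[C@H](OCCOCC)[C@@H](O)[C@@H](c3cc(OCc4ccccc4)c(OCc4ccccc4)c(OCc4ccccc4)c3)Oc2c1 | intermediate
9 | (−)-epigallocatechin (2R,3R) | O[C@@H]1Cc2c(O)cc(O)cc2O[C@@H]1c1cc(O)c(O)c(O)c1 | starting material
10 | (2R,3R)-5,7-bis(benzyloxy)-2-[3,4,5-tris(benzyloxy)phenyl]chroman-3-ol (5,7,3′,4′,5′-penta-O-benzyl-epigallocatechin, 2,3-cis) | O[C@@H]1Cc2c(OCc3ccccc3)cc(OCc3ccccc3)cc2O[C@@H]1c1cc(OCc2ccccc2)c(OCc2ccccc2)c(OCc2ccccc2)c1 | intermediate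
11 | 3,4,5-tris(benzyloxy)benzoic acid | O=C(O)c1cc(OCc2ccccc2)c(OCc2ccccc2)c(OCc2ccccc2)c1 | starting material
12 | 5,7,3′,4′,5′,3″,4″,5″-octa-O-benzyl-epigallocatechin 3-O-gallate (octa-O-benzyl-EGCG) | O=C(O[C@@H]1Cc2c(OCc3ccccc3)cc(OCc3ccccc3)cc2O[C@@H]1c1cc(OCc2ccccc2)c(OCc2ccccc2)c(OCc2ccccc2)c1)c1cc(OCc2ccccc2)c(OCc2ccccc2)c(OCc2ccccc2)c1 | intermediate
13 | 8-bromo-octa-O-benzyl-EGCG | O=C(O[C@@H]1Cc2c(OCc3ccccc3)cc(OCc3ccccc3)c(Br)c2O[C@@H]1c1cc(OCc2ccccc2)c(OCc2ccccc2)c(OCc2ccccc2)c1)c1cc(OCc2ccccc2)c(OCc2ccccc2)c(OCc2ccccc2)c1 | intermediate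
14 | penta-O-benzyl-epigallocatechin-(4β→6)-8-bromo-octa-O-benzyl-EGCG (upper unit 2R,3R, 4-aryl trans to the free 3-OH) | c1ccccc1COc1cc(OCc2ccccc2)c2[C@H](c3c(OCc4ccccc4)c4C[C@@H](OC(=O)c5cc(OCc6ccccc6)c(OCc6ccccc6)c(OCc6ccccc6)c5)[C@@H](c5cc(OCc6ccccc6)c(OCc6ccccc6)c(OCc6ccccc6)c5)Oc4c(Br)c3OCc3ccccc3)[C@@H](O)[C@@H](c3cc(OCc4ccccc4)c(OCc4ccccc4)c(OCc4ccccc4)c3)Oc2c1 | intermediate
15 | epigallocatechin-(4β→6)-epigallocatechin 3-O-gallate (CNP0204196.2) | O=C(O[C@@H]1Cc2c(cc(O)c([C@H]3c4c(O)cc(O)cc4O[C@H](c4cc(O)c(O)c(O)c4)[C@@H]3O)c2O)O[C@@H]1c1cc(O)c(O)c(O)c1)c1cc(O)c(O)c(O)c1 | target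

**Count and risks**
Total step count: 10. Longest linear sequence: 7 steps (steps 1–5, 9, 10); steps 6–8 prepare the lower unit in parallel.

Steps most likely to fail:

1. Step 3, loss of enantiocontrol. The product C2–O bond is itself allylic and benzylic, so acid-mediated re-ionisation, or an uncatalysed dehydration and electrocyclisation of 4, would erode the enantiomeric purity. The fallback sets out from 4 and comes back at 14. Brief treatment of 4 with an achiral acid (AcOH, THF, rt) closes the ring without stereocontrol and gives 5 together with its mirror image, the (2R)-flavene F1. The racemate would be taken through the conditions of steps 4 and 5, which give, next to 6, 7 and 8, the enantiomeric bromohydrin F2, the enantiomeric epoxide F3 (in the flask) and the enantiomeric 4-alkoxy alcohol F4. Coupling of this racemic electrophile with enantiopure 13 under the conditions of step 9 gives two diastereomers, 14 and the dimer with the mirror-image upper unit F5, which should be separable by chromatography. The stereochemical problem is thus moved from catalyst control to a separation against the chiral-pool lower unit, at the cost of half of the upper-unit material.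

2. Step 4, wrong chemoselectivity of the bromonium source. Electrophilic bromination of the very electron-rich A-ring, or oxidation of the 2H-chromene towards the flavylium ion, could compete with bromohydrin formation. The fallback sets out from 5 and comes back at 8; it also bypasses step 5, where a hydride shift in the opened epoxide could compete with alcoholysis. Hydroboration–oxidation of 5 (BH3·THF; NaOH, H2O2), which on flav-3-enes places boron at C3 anti to the 2-aryl group, should give the 2,3-trans alcohol (2R,3S)-penta-O-benzyl-gallocatechin F6. Dess–Martin oxidation should give the flavan-3-one F7. L-Selectride reduction at −78 °C from the face opposite the aryl group should invert C3 and give the 2,3-cis alcohol 10, the same compound that step 6 makes from 9. Oxidation of C4 of 10 with DDQ in CH2Cl2 in the presence of 2-ethoxyethanol then gives 8.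

3. Step 9, self-condensation and slow coupling. The electrophile can react through its own nucleophilic C6/C8 positions to give oligomers, and the hindered, bromine-deactivated C6 of 13 may attack slowly. The fallback sets out from 8 and comes back at 15. The nucleophilicity of the upper A-ring would be switched off first by brominating 8 at C8 (NBS, CH2Cl2, −78 °C) to the 8-bromo electrophile F8. F8 can then be used in near-equimolar amount with 13 (TMSOTf, CH2Cl2, −40 °C) to give the dibromo dimer F9. The hydrogenolysis conditions of step 10 remove both bromine atoms together with the thirteen benzyl groups and give 15.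

**Further compounds**
F1 | step 3 | (2R)-5,7-bis(benzyloxy)-2-[3,4,5-tris(benzyloxy)phenyl]-2H-chromene (enantiomer of 5) | c1ccccc1COc1cc(OCc2ccccc2)c2C=C[C@H](c3cc(OCc4ccccc4)c(OCc4ccccc4)c(OCc4ccccc4)c3)Oc2c1
F2 | step 3 | (2S,3R,4S)-5,7-bis(benzyloxy)-3-bromo-2-[3,4,5-tris(benzyloxy)phenyl]chroman-4-ol (enantiomer of 6) | c1ccccc1COc1cc(OCc2ccccc2)c2[C@H](O)[C@@H](Br)[C@H](c3cc(OCc4ccccc4)c(OCc4ccccc4)c(OCc4ccccc4)c3)Oc2c1
F3 | step 3 | (2S,3S,4S)-5,7-bis(benzyloxy)-3,4-epoxy-2-[3,4,5-tris(benzyloxy)phenyl]chroman (enantiomer of 7) | c1ccccc1COc1cc(OCc2ccccc2)c2[C@@H]3O[C@@H]3[C@H](c3cc(OCc4ccccc4)c(OCc4ccccc4)c(OCc4ccccc4)c3)Oc2c1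
F4 | step 3 | (2S,3S,4R)-5,7-bis(benzyloxy)-4-(2-ethoxyethoxy)-2-[3,4,5-tris(benzyloxy)phenyl]chroman-3-ol (enantiomer of 8) | c1ccccc1COc1cc(OCc2ccccc2)c2[C@@H](OCCOCC)[C@H](O)[C@H](c3cc(OCc4ccccc4)c(OCc4ccccc4)c(OCc4ccccc4)c3)Oc2c1
F5 | step 3 | ent-(penta-O-benzyl-epigallocatechin)-(4α→6)-8-bromo-octa-O-benzyl-EGCG (upper unit 2S,3S, 4-aryl trans to 3-OH; diastereomer of 14) | c1ccccc1COc1cc(OCc2ccccc2)c2[C@@H](c3c(OCc4ccccc4)c4C[C@@H](OC(=O)c5cc(OCc6ccccc6)c(OCc6ccccc6)c(OCc6ccccc6)c5)[C@@H](c5cc(OCc6ccccc6)c(OCc6ccccc6)c(OCc6ccccc6)c5)Oc4c(Br)c3OCc3ccccc3)[C@H](O)[C@H](c3cc(OCc4ccccc4)c(OCc4ccccc4)c(OCc4ccccc4)c3)Oc2c1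
F6 | step 4 | (2R,3S)-5,7-bis(benzyloxy)-2-[3,4,5-tris(benzyloxy)phenyl]chroman-3-ol (penta-O-benzyl-gallocatechin, 2,3-trans) | c1ccccc1COc1cc(OCc2ccccc2)c2C[C@H](O)[C@@H](c3cc(OCc4ccccc4)c(OCc4ccccc4)c(OCc4ccccc4)c3)Oc2c1
F7 | step 4 | (2R)-5,7-bis(benzyloxy)-2-[3,4,5-tris(benzyloxy)phenyl]chroman-3-one | c1ccccc1COc1cc(OCc2ccccc2)c2CC(=O)[C@@H](c3cc(OCc4ccccc4)c(OCc4ccccc4)c(OCc4ccccc4)c3)Oc2c1
F8 | step 9 | (2R,3R,4S)-5,7-bis(benzyloxy)-8-bromo-4-(2-ethoxyethoxy)-2-[3,4,5-tris(benzyloxy)phenyl]chroman-3-ol | c1ccccc1COc1cc(OCc2ccccc2)c2[C@H](OCCOCC)[C@@H](O)[C@@H](c3cc(OCc4ccccc4)c(OCc4ccccc4)c(OCc4ccccc4)c3)Oc2c1Br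
F9 | step 9 | 8-bromo-penta-O-benzyl-epigallocatechin-(4β→6)-8-bromo-octa-O-benzyl-EGCG | c1ccccc1COc1cc(OCc2ccccc2)c2[C@H](c3c(OCc4ccccc4)c4C[C@@H](OC(=O)c5cc(OCc6ccccc6)c(OCc6ccccc6)c(OCc6ccccc6)c5)[C@@H](c5cc(OCc6ccccc6)c(OCc6ccccc6)c(OCc6ccccc6)c5)Oc4c(Br)c3OCc3ccccc3)[C@@H](O)[C@@H](c3cc(OCc4ccccc4)c(OCc4ccccc4)c(OCc4ccccc4)c3)Oc2c1Br
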